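Dielsianone is disconnected at the two C–C bonds that flank its vicinal dicarbonyl: C6 of benzo ring A to CO, and CO to C1' of anisyl ring C. This C=O/C=O pair is read as an oxalyl dication and supplied as the bis(N-methoxy-N-methyl)amide of oxalic acid. In one flask a C6-lithiated chroman and then an anisyl Grignard reagent each add once. The unsymmetrical benzil thus emerges at its final oxidation level, and no ring or lasting stereocentre is made. The precursor is 6-bromo-5,8-dimethoxy-2,2-dimethylchroman, with C3–C4 saturated and O5 and O8 as methyl ethers, three steps from 2,5-dimethoxyphenol. Chelation-directed O5 demethylation and C3–C4 dehydrogenation complete the synthesis.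

Key step: step 4

Remark: all bicyclic compounds carry chroman numbering (O1, C2, C3, C4, C4a, C5–C8, C8a). Ring A is the benzo ring, ring B the pyran ring and ring C the anisyl ring. The target has no stereocentre.

Step 1
Reactants: 1 2,5-dimethoxyphenol; 2 3-methylbut-2-enal
Product: 5 5,8-dimethoxy-2,2-dimethyl-2H-chromene, via benzodioxaborinine 3 (not isolated), via ortho-quinone methide 4 (not isolated)
Conditions: 2 (1.5 equiv), PhB(OH)2 (1.0 equiv), AcOH, toluene, reflux, Dean–Stark
Reagents that add atoms: phenylboronic acid, OB(O)c1ccccc1 (its PhB unit is present only in intermediate 3 and is absent from 5)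
Why: The phenylboronic acid-mediated condensation of a phenol with an enal is a known 2H-chromene synthesis in which the boron tether hands the aldehyde carbon to the only free ortho carbon of 1 (between OH and the C5 methoxy group) to give 3, thermal extrusion of the PhBO unit unmasks 4, and an oxa-6π electrocyclisation of 4 closes ring B, so para attack is excluded by design.

Step 2
Reactants: 5 5,8-dimethoxy-2,2-dimethyl-2H-chromene
Product: 6 5,8-dimethoxy-2,2-dimethylchroman
Conditions: H2 (1 atm), 10% Pd/C, EtOAc, rt
Reagents that add atoms: none
Why: Heterogeneous catalytic hydrogenation saturates the styrene-like C3=C4 bond under conditions that spare aryl ethers and the arene, creates no stereocentre, and removes the one site that would otherwise compete with ring A for the brominating agent in the next step.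

Step 3
Reactants: 6 5,8-dimethoxy-2,2-dimethylchroman
Product: 7 6-bromo-5,8-dimethoxy-2,2-dimethylchroman
Conditions: NBS (1.0 equiv), MeCN, 0 °C → rt, dark
Reagents that add atoms: N-bromosuccinimide, O=C1CCC(=O)N1Br
Why: Electrophilic aromatic bromination with NBS in a polar solvent should go to C6, which is para to the conformationally locked O1 and ortho to the C5 methoxy group, while C7 is conjugated with one oxygen only (the same bias that sends 1,2,4-trialkoxybenzenes to their C5), and darkness and low temperature hold back radical attack at benzylic C4.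

Step 4
Reactants: 7 6-bromo-5,8-dimethoxy-2,2-dimethylchroman; 8 N,N'-dimethoxy-N,N'-dimethyloxamide; 9 4-methoxyphenylmagnesium bromide (commercial THF solution, titrated)
Product: 13 1-(5,8-dimethoxy-2,2-dimethylchroman-6-yl)-2-(4-methoxyphenyl)ethane-1,2-dione, via aryllithium 10 (not isolated), via lithium mono-adduct 11 (not isolated), via mixed bis-adduct 12 (not isolated)
Conditions: n-BuLi (1.0 equiv), THF, −78 °C; cannula transfer into 8 (1.1 equiv), THF, −78 °C; 9 (1.5 equiv), −78 → 0 °C; cold 1 M HCl
Reagents that add atoms: n-butyllithium, [Li]CCCC (its lithium is present only in intermediates 10, 11 and 12 and is absent from 13)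
Why: Bromine–lithium exchange turns 7 into aryllithium 10, whose C–Li bond is held by the neighbouring C5 methoxy oxygen, and slow transfer of 10 into a small excess of 8 at −78 °C gives one acyl addition to form 11, in which lithium bridges the alkoxide and the N-methoxy oxygen so that the tetrahedral carbon cannot eject the amine. Grignard reagent 9 then finds a single remaining C=O, adds to it to give 12, and cold aqueous acid breaks down both hemiaminal carbons together, which unveils the C6–CO–CO–C1' diketone without any redox adjustment. The closest known reaction type is the Weinreb ketone synthesis in its twofold form, the successive addition of two different organometallic reagents to this same oxamide to give unsymmetrical 1,2-diketones. No ring is closed, and the hemiaminal stereocentres of 11 and 12 are transient and vanish on hydrolysis, so no stereocontrol is needed. The step needs exactly one C–C bond per carbonyl and one aryl group of each kind: the chelates block over-addition, inverse addition of one equivalent of the ortho-substituted 10 keeps free 8 in excess over 10 at all times, the anionic and crowded 11 resists a second bulky aryllithium, and the cheap 9 is used in excess only once 10 is consumed. The saturated C3–C4 unit and the ether groups of 7 offer no acidic or electrophilic site to either organometallic.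

Step 5
Reactants: 13 1-(5,8-dimethoxy-2,2-dimethylchroman-6-yl)-2-(4-methoxyphenyl)ethane-1,2-dione
Product: 15 1-(5-hydroxy-8-methoxy-2,2-dimethylchroman-6-yl)-2-(4-methoxyphenyl)ethane-1,2-dione, via dichloroboron chelate 14 (not isolated)
Conditions: BCl3 (2 equiv, 1 M in CH2Cl2), CH2Cl2, −78 → 0 °C; then ice-water
Reagents that add atoms: boron trichloride, ClB(Cl)Cl (its BCl2 unit is present only in intermediate 14 and is absent from 15)
Why: Chelation-controlled Lewis acid cleavage of an aryl methyl ether: BCl3 is clamped between the C6 ketone oxygen and O5 in a six-membered chelate, so chloride takes only the methyl group of that crowded, out-of-plane ether to give 14, whereas the C8 and C4' methyl ethers and the ring B ether have no neighbouring carbonyl group and should survive at or below 0 °C, and water then frees the hydrogen-bonded phenol.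

Step 6
Reactants: 15 1-(5-hydroxy-8-methoxy-2,2-dimethylchroman-6-yl)-2-(4-methoxyphenyl)ethane-1,2-dione
Product: 16 dielsianone
Conditions: DDQ (1.3 equiv), dry 1,4-dioxane, reflux
Reagents that add atoms: none
Why: DDQ dehydrogenation of 2,2-dimethylchromans to 2H-chromenes is well known for ortho-acylphenols of this kind: hydride abstraction from benzylic C4 is assisted by O1 and the C5 hydroxyl, both ortho to C4a, proton loss from C3 then places the alkene in conjugation with ring A, and the dry solvent denies water to the competing oxidative demethylation of the para-methoxyphenol.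

Compound list
1 | 2,5-dimethoxyphenol | COc1ccc(OC)c(O)c1 | starting material
2 | 3-methylbut-2-enal | CC(C)=CC=O | starting material
3 | 5,8-dimethoxy-4-(2-methylprop-1-en-1-yl)-2-phenyl-4H-1,3,2-benzodioxaborinine (racemic) | COc1ccc(OC)c2c1OB(c1ccccc1)OC2C=C(C)C | intermediate
4 | (6Z)-2,5-dimethoxy-6-(3-methylbut-2-en-1-ylidene)cyclohexa-2,4-dien-1-one (ortho-quinone methide) | COC1=CC=C(OC)/C(=C/C=C(C)C)C1=O | intermediate
5 | 5,8-dimethoxy-2,2-dimethyl-2H-chromene | COc1ccc(OC)c2c1OC(C)(C)C=C2 | intermediate
6 | 5,8-dimethoxy-2,2-dimethylchroman | COc1ccc(OC)c2c1OC(C)(C)CC2 | intermediate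
7 | 6-bromo-5,8-dimethoxy-2,2-dimethylchroman | COc1cc(Br)c(OC)c2c1OC(C)(C)CC2 | intermediate
8 | N,N'-dimethoxy-N,N'-dimethyloxamide | CON(C)C(=O)C(=O)N(C)OC | starting material
9 | 4-methoxyphenylmagnesium bromide | COc1ccc([Mg]Br)cc1 | starting material
10 | (5,8-dimethoxy-2,2-dimethylchroman-6-yl)lithium | COc1cc([Li])c(OC)c2c1OC(C)(C)CC2 | intermediate
11 | lithium 1-(5,8-dimethoxy-2,2-dimethylchroman-6-yl)-1,2-bis[methoxy(methyl)amino]-2-oxoethan-1-olate (racemic mono-adduct) | COc1cc(C(O[Li])(N(C)OC)C(=O)N(C)OC)c(OC)c2c1OC(C)(C)CC2 | intermediate
12 | 1-(5,8-dimethoxy-2,2-dimethylchroman-6-yl)-2-(4-methoxyphenyl)-1,2-bis[methoxy(methyl)amino]ethane-1,2-diolate, O–Li at the chromanyl carbon, O–MgBr at the anisyl carbon (mixture of diastereomers) | COc1ccc(C(O[Mg]Br)(N(C)OC)C(O[Li])(N(C)OC)c2cc(OC)c3c(c2OC)CCC(C)(C)O3)cc1 | intermediate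
13 | 1-(5,8-dimethoxy-2,2-dimethylchroman-6-yl)-2-(4-methoxyphenyl)ethane-1,2-dione | COc1ccc(C(=O)C(=O)c2cc(OC)c3c(c2OC)CCC(C)(C)O3)cc1 | intermediate
14 | O5-dichloroboryl chelate of 15 | COc1ccc(C(=O)C(=O)c2cc(OC)c3c(c2OB(Cl)Cl)CCC(C)(C)O3)cc1 | intermediate
15 | 1-(5-hydroxy-8-methoxy-2,2-dimethylchroman-6-yl)-2-(4-methoxyphenyl)ethane-1,2-dione | COc1ccc(C(=O)C(=O)c2cc(OC)c3c(c2O)CCC(C)(C)O3)cc1 | intermediate
16 | dielsianone, 1-(5-hydroxy-8-methoxy-2,2-dimethyl-2H-chromen-6-yl)-2-(4-methoxyphenyl)ethane-1,2-dione | COc1ccc(C(=O)C(=O)c2cc(OC)c3c(c2O)C=CC(C)(C)O3)cc1 | target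

Total step count: 6. Longest linear sequence: 6 steps (1 → 5 → 6 → 7 → 13 → 15 → 16).

Steps most likely to fail

Step 4. The first tetrahedral adduct may break down before the Grignard reagent has reacted, which would expose a ketone to over-addition. The aryllithium may also add at both amide ends, be lost by proton transfer, or act as a base on the N-methoxy group. The fallback sets out from 7 and comes back at 13. It brings in the two linker carbons as an alkyne and oxidises them afterwards. Sonogashira coupling of 7 with commercial 4-ethynylanisole (C#Cc1ccc(OC)cc1; PdCl2(PPh3)2, CuI, Et3N, DMF, 80 °C) should give 6-[(4-methoxyphenyl)ethynyl]-5,8-dimethoxy-2,2-dimethylchroman F1. The known diarylalkyne-to-benzil oxidation (PdI2 cat., DMSO, 140 °C) should then convert F1 into 13.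

Step 6. Hydride abstraction may be slow on the acyl-bearing ring. The para-methoxyphenol unit may be oxidised towards a quinone by traces of water, or the chromene may be oxidised further. The fallback sets out from 13 and comes back at 16. It replaces hydride abstraction by radical halogenation and elimination, and moves the demethylation to the end.
- Wohl–Ziegler bromination of 13 at benzylic C4 (NBS, AIBN, PhCF3, reflux) should give 1-(4-bromo-5,8-dimethoxy-2,2-dimethylchroman-6-yl)-2-(4-methoxyphenyl)ethane-1,2-dione F2.
- E2 dehydrobromination (DBU, toluene, rt → 80 °C) should give 1-(5,8-dimethoxy-2,2-dimethyl-2H-chromen-6-yl)-2-(4-methoxyphenyl)ethane-1,2-dione F3.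
- The mild chelation-directed demethylation with MgI2·OEt2 (THF, 60 °C), which tolerates the acid-sensitive chromene, should pass through the iodomagnesium phenolate of 16 F4. Dilute HCl should then release 16.

Step 1. C–C bond formation at the crowded carbon between two oxygens may be slow, so that self-condensation and polymerisation of the enal under long heating in acid take over. The fallback sets out from 1 and comes back at 5. It builds ring B by a sigmatropic route that is ortho-specific by mechanism. O-Alkylation of 1 with 3-chloro-3-methylbut-1-yne (C#CC(C)(C)Cl; DBU, CuCl2 cat., MeCN, 0 °C) should give 1,4-dimethoxy-2-[(2-methylbut-3-yn-2-yl)oxy]benzene F5. Heating (N,N-diethylaniline, 190 °C) should then trigger an aromatic propargyl Claisen rearrangement to 3,6-dimethoxy-2-(3-methylbuta-1,2-dien-1-yl)phenol F6. A 1,5-hydrogen shift in F6 leads to 4, and electrocyclisation of 4 gives 5.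

Further compounds
F1 | step 4 | 6-[(4-methoxyphenyl)ethynyl]-5,8-dimethoxy-2,2-dimethylchroman | COc1ccc(C#Cc2cc(OC)c3c(c2OC)CCC(C)(C)O3)cc1
F2 | step 6 | 1-(4-bromo-5,8-dimethoxy-2,2-dimethylchroman-6-yl)-2-(4-methoxyphenyl)ethane-1,2-dione (racemic) | COc1ccc(C(=O)C(=O)c2cc(OC)c3c(c2OC)C(Br)CC(C)(C)O3)cc1
F3 | step 6 | 1-(5,8-dimethoxy-2,2-dimethyl-2H-chromen-6-yl)-2-(4-methoxyphenyl)ethane-1,2-dione | COc1ccc(C(=O)C(=O)c2cc(OC)c3c(c2OC)C=CC(C)(C)O3)cc1
F4 | step 6 | iodomagnesium phenolate of 16 | COc1ccc(C(=O)C(=O)c2cc(OC)c3c(c2O[Mg]I)C=CC(C)(C)O3)cc1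
F5 | step 1 | 1,4-dimethoxy-2-[(2-methylbut-3-yn-2-yl)oxy]benzene | COc1ccc(OC)c(OC(C)(C)C#C)c1
F6 | step 1 | 3,6-dimethoxy-2-(3-methylbuta-1,2-dien-1-yl)phenol | COc1ccc(OC)c(C=C=C(C)C)c1O
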